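The ratio of Z to X cannot be read at the first alpha reading: at 0.250 min that run shows Z 2.9 % and X 0 %, against a scatter of 0.5 percentage points.

common to all: Q 0.23 mM (held)

| run | J | D | remark | time |
|---|---|---|---|---|
| alpha | 2 mM | 0.25 mM | run made earlier |  |
| gamma | 2 mM | 0.38 mM | run made earlier |  |
| eta | 3 mM | 0.50 mM | run made earlier |  |
| flask | 2.0 mM | 0.500 mM |  | 5.0 min |

| run | time / min | Z / % | X / % |
|---|---|---|---|
| alpha | 0.250 | 2.9 | 0 |
| alpha | 0.333 | 4.3 | 1.4 |
| alpha | 0.500 | 6.2 | 2.8 |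
| alpha | 0.833 | 11.5 | 3.0 |
| alpha | 1.33 | 17.7 | 4.3 |
| alpha | 2.00 | 27.2 | 8.7 |
| alpha | 3.00 | 38.2 | 12.1 |
| gamma | 0.167 | 1.7 | 0.5 |
| gamma | 0.500 | 5.6 | 1.6 |
| gamma | 0.833 | 10.3 | 2.5 |
| gamma | 1.33 | 16.7 | 6.1 |
| gamma | 2.00 | 26.3 | 9.5 |
| gamma | 2.50 | 31.1 | 11.2 |
| gamma | 3.00 | 36.2 | 13.4 |
| eta | 0.250 | 3.0 | 1.1 |
| eta | 0.833 | 9.6 | 3.5 |
| eta | 1.33 | 16.1 | 5.1 |
| eta | 2.00 | 22.5 | 8.4 |
| eta | 3.00 | 32.3 | 11.7 |

(scatter of a reading: 0.5 percentage points)

- at the start none of Q is in solution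

- ratio of Z to X at 8.0 s
- ratio of Z to X at 50 s
- ratio of Z to X at 5.0 min
- which of Z and X there is more of at 5.0 min

The last readings, at 3.00 min, carry more weight. From above, the alpha run gives a ratio of 3.16. From below, the gamma run gives 2.70, and the eta run reads 2.76. Each end rests on a single X near 12.1 %, so the runs are pooled: total Z over total X at those readings gives 2.87. This is the late split, a selectivity read from the amounts formed, and it is the nearly constant quantity to freeze. This reckoning commits to it at 5.0 min, with Z ahead of X. One caution stands: the flask charges J to D at 4.00, lower than the 5.26 of the gamma run, the lowest of the runs, so the freeze reaches beyond them.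

The forecast gives 2.9 at 8.0 s (2 to 4), 2.9 at 50 s (2.5 to 3.4) and 2.9 at 5.0 min (2.4 to 3.7), with Z leading, “suggesting parallel paths sharing the same dependence”. Its value at 5.0 min lies inside the bracket.

The flask gives 2.98 at 8.0 s, 2.81 at 50 s and 2.69 at 5.0 min, beside the lower end of the bracket, with Z at 52.3 % and X at 19.4 %.

    J ⇌ D (K = 0.300, k = 0.00755 s⁻¹)
    J + L → Z (k = 26.6 L mol⁻¹ s⁻¹)
    L + D → X (k = 34.7 L mol⁻¹ s⁻¹)
    D → G (k = 5.79 × 10⁻⁵ s⁻¹)
    Q ⇌ L, rate k5*(csat - [L]) (kL = 0.0810 s⁻¹)

Long past the latest time the ratio in the flask reads 2.69, so its drift of 0.290 from the value at 8.0 s is smaller than the bracket's width of 0.460. The split times the flask's X gives Z at 55.7 %, against the 52.3 % found. In the neighbour flask charged with 8.0 mM of J, the split times its X of 11.6 % gives 33.3 %, and that flask holds Z at 33.2 % after 5.00 min.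

Readings and results were generated by integration with constants of no real substance, and the scatter is random.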